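**Strategy**

The plan rests on one disconnection: take C8a out of the seven-membered ring. The remaining atoms C3a, C4, C5, C6, C7 and C8 carry isopropyl (C4), oxygen (C5) and methyl (C7) exactly as thymol does, so a carbene carbon inserted between the two adjacent unsubstituted arene carbons (C3a and C8) completes that ring and brings C1 along as an ester. One Buchner ring expansion of the intact arene, thymol methyl ether, with ethyl diazoacetate forms C8a–C3a and C8a–C8, the seven-membered ring and the C8a stereocentre. C8a then steers a trans conjugate methallylation at C3a, metathesis closes the cyclopentene at C1=C2, and hydroxyl-directed steps set C5, C7 and the epoxide.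

Key step: step 1

**Remarks and assumptions (one line each)**

- Locants follow the azulene numbering of the target (C1–C2 epoxide, C2 methyl, C3, C3a, C4 isopropyl, C5 ester oxygen, C6, C7 carbinol, C8, C8a); β is the face of H-8a, α the opposite face.
- Target configuration read from the SMILES: 1α,2α-epoxide, 2β-methyl, H-3a α, 4α-isopropyl, 5β-acyloxy, 7α-hydroxy, 7β-methyl, H-8a β (trans ring fusion).
- Compound 1 (2-isopropyl-5-methylanisole) is taken as a purchased flavour chemical.
- In 4 the ester-bearing carbon lies between two CH carbons, so the correct locants are 3 (isopropyl), 4 (methoxy) and 6 (methyl); the locants 2, 3 and 5 belong to norcaradiene 3.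
- Assumption: the S-configured catalyst delivers (1S)-4; if the sense of induction is opposite, the R-configured catalyst is used in the same way.

**Route**

Step 1
Reactants: 1 thymol methyl ether (10 equiv, also the solvent); 2 ethyl diazoacetate
Product: 4 ethyl (1S)-4-methoxy-6-methyl-3-(propan-2-yl)cyclohepta-2,4,6-triene-1-carboxylate, via norcaradiene 3 (not isolated)
Conditions: Rh2(S-PTTL)4 [dirhodium tetrakis(N-phthaloyl-(S)-tert-leucinate)] 1 mol%, neat 1, 2 added over 10 h, 20 °C
Reagents that add atoms: ethyl diazoacetate (2), CCOC(=O)C=[N+]=[N-]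
Why: Proposed new method: the divalent-rhodium carbene formed from 2 by loss of N2 adds across the C3a–C8 bond of 1 (arene cyclopropanation) and norcaradiene 3 opens by disrotatory 6π electrocyclic ring opening, so that C8a ends up bonded to C3a and C8 inside the new ring. The closest known reaction type is the racemic Buchner ring expansion of alkoxyarenes with diazoacetates under dirhodium carboxylate catalysis, together with enantioselective cyclopropanations and intramolecular Buchner reactions with chiral dirhodium carboxylates; the new element is enantiocontrol in the intermolecular arene case. The seven-membered ring closes by [2+1] cycloaddition followed by electrocyclic cleavage of the C3a–C8 bond (ring expansion). C8a, the only new stereocentre, should be set by the chiral carboxylate pocket, which has to fix both the arene face and the orientation of the ester on the carbene. C8a should survive because the ring cannot delocalise an α-anion without becoming an 8π cycloheptatrienide. Site selectivity for the C3a–C8 bond is secured by the substrate, since it is the only arene bond with two hydrogens and C8 is para to the methoxy group, and slow addition of 2 to excess 1 should suppress carbene dimerisation.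

Step 2
Reactants: 4 ethyl (1S)-4-methoxy-6-methyl-3-(propan-2-yl)cyclohepta-2,4,6-triene-1-carboxylate; 5 methyltriphenylphosphonium bromide
Product: 7 (7S)-7-ethenyl-3-methoxy-5-methyl-2-(propan-2-yl)cyclohepta-1,3,5-triene, via aldehyde 6 (not isolated)
Conditions: i-Bu2AlH (1.1 equiv), CH2Cl2, −78 °C; then Ph3P=CH2 (from 5, KN(SiMe3)2, THF), −78 to 20 °C; product kept cold and used at once
Reagents that add atoms: methyltriphenylphosphonium bromide (5), C[P+](c1ccccc1)(c1ccccc1)c1ccccc1.[Br-]
Why: One-pot DIBAL half-reduction and Wittig methylenation, in which the aluminium hemiacetal should release aldehyde 6 only as the ylide consumes it, a protocol known to spare α-stereocentres, so C8a is carried through unchanged.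

Step 3
Reactants: 7 (7S)-7-ethenyl-3-methoxy-5-methyl-2-(propan-2-yl)cyclohepta-1,3,5-triene
Product: 8 (4R)-4-ethenyl-6-methyl-2-(propan-2-yl)cyclohepta-2,6-dien-1-one
Conditions: 0.5 M aq. HCl, THF, 0 °C, short contact time
Reagents that add atoms: water, O
Why: Acid hydrolysis of the dienol ether (C-protonation, hydration of the oxocarbenium ion, loss of methanol) should give the cross-conjugated dienone under conditions too mild to move the C8a hydrogen.

Step 4
Reactants: 8 (4R)-4-ethenyl-6-methyl-2-(propan-2-yl)cyclohepta-2,6-dien-1-one; 9 2-methylallylmagnesium chloride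
Product: 12 5-ethenyl-3-methyl-6-(2-methylprop-2-en-1-yl)-7-(propan-2-yl)cyclohept-2-en-1-one (all-trans: 8aα-vinyl; 3aβ-methallyl; 4α-isopropyl), via silyl dienol ether 10 (not isolated), via 4-epimer 11 (not isolated)
Conditions: 9, CuBr·SMe2, Me3SiCl, THF, −78 °C; 1 M aq. HCl work-up; then DBU (0.2 equiv), CH2Cl2, 20 °C
Reagents that add atoms: 2-methylallylmagnesium chloride (9), CC(=C)C[Mg]Cl; chlorotrimethylsilane, C[Si](C)(C)Cl (retained only in 10)
Why: Silyl-accelerated allylcopper conjugate addition should attack the mono-substituted β-carbon C3a (the C7 terminus is β,β-disubstituted) from the face opposite the C8a vinyl group, which sets C3a trans to C8a; DBU then equilibrates C4 α to the ketone to the trans isopropyl isomer and keeps C6=C7 in conjugation.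

Step 5
Reactants: 12 all-trans 5-ethenyl-3-methyl-6-(2-methylprop-2-en-1-yl)-7-(propan-2-yl)cyclohept-2-en-1-one
Product: 13 4α-isopropyl-2,7-dimethyl-3,3a,4,5,8,8a-hexahydroazulen-5-one (H-3a α; H-8a β; trans-fused)
Conditions: second-generation Grubbs catalyst RuCl2(=CHPh)(H2IMes)(PCy3) 5 mol%, CH2Cl2, 40 °C
Reagents that add atoms: none
Why: Ring-closing metathesis of the vinyl and 2-methylallyl groups should form the trisubstituted C1=C2 bond in a five-membered ring with loss of ethene; the trans fusion is already fixed at C3a and C8a and the trisubstituted enone should not take part.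

Step 6
Reactants: 13 trans-fused 4α-isopropyl-2,7-dimethyl-3,3a,4,5,8,8a-hexahydroazulen-5-one
Product: 14 4α-isopropyl-2,7-dimethyl-3,3a,4,5,8,8a-hexahydroazulen-5α-ol
Conditions: LiBH(s-Bu)3, THF, −78 °C
Reagents that add atoms: none
Why: 1,2-Reduction of a β,β-disubstituted enone by a bulky trialkylborohydride, which should attack C5 from the β face (equatorial approach, away from axial H-3a) and give the axial 5α-alcohol cis to the isopropyl group.

Step 7
Reactants: 14 4α-isopropyl-2,7-dimethyl-3,3a,4,5,8,8a-hexahydroazulen-5α-ol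
Product: 15 6α,7α-epoxy-4α-isopropyl-2,7β-dimethyl-3,3a,4,5,6,7,8,8a-octahydroazulen-5α-ol
Conditions: VO(acac)2 5 mol%, t-BuOOH, CH2Cl2, 0 to 20 °C
Reagents that add atoms: tert-butyl hydroperoxide, CC(C)(C)OO
Why: Vanadium-catalysed hydroxyl-directed epoxidation of a cyclic allylic alcohol should deliver oxygen syn to the 5α-hydroxyl, which sets C7–O α, and should leave the isolated C1=C2 bond untouched.

Step 8
Reactants: 15 6α,7α-epoxy-4α-isopropyl-2,7β-dimethyl-3,3a,4,5,6,7,8,8a-octahydroazulen-5α-ol
Product: 16 6α,7α-epoxy-4α-isopropyl-2,7β-dimethyl-3,3a,4,6,7,8,8a-heptahydroazulen-5-one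
Conditions: Dess–Martin periodinane, NaHCO3, CH2Cl2, 0 to 20 °C
Reagents that add atoms: none
Why: Dess–Martin oxidation of the secondary alcohol under buffered conditions; the epoxide and the alkene are inert and no stereocentre is touched.

Step 9
Reactants: 16 6α,7α-epoxy-4α-isopropyl-2,7β-dimethyl-3,3a,4,6,7,8,8a-heptahydroazulen-5-one
Product: 17 7α-hydroxy-4α-isopropyl-2,7β-dimethyl-3,3a,4,6,7,8,8a-heptahydroazulen-5-one
Conditions: SmI2 (2.2 equiv), THF–MeOH, −90 °C
Reagents that add atoms: none
Why: Samarium diiodide reduction of an α,β-epoxy ketone cleaves only the C6–O bond next to the ketyl, so the tertiary 7α-alcohol should keep the configuration of the epoxide.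

Step 10
Reactants: 17 7α-hydroxy-4α-isopropyl-2,7β-dimethyl-3,3a,4,6,7,8,8a-heptahydroazulen-5-one
Product: 18 4α-isopropyl-2,7β-dimethyl-3,3a,4,5,6,7,8,8a-octahydroazulene-5β,7α-diol
Conditions: Me4NBH(OAc)3, MeCN–AcOH, −30 °C
Reagents that add atoms: none
Why: Evans–Saksena reduction, in which the 7α-alkoxy(diacetoxy)borohydride should deliver hydride intramolecularly to the α face of C5 and give the 5β-alcohol, anti to the directing hydroxyl and trans to the isopropyl group.

Step 11
Reactants: 18 4α-isopropyl-2,7β-dimethyl-3,3a,4,5,6,7,8,8a-octahydroazulene-5β,7α-diol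
Product: 19 1α,2α-epoxy-4α-isopropyl-2β,7β-dimethyldecahydroazulene-5β,7α-diol
Conditions: VO(acac)2 10 mol%, t-BuOOH, toluene, 20 to 40 °C
Reagents that add atoms: tert-butyl hydroperoxide, CC(C)(C)OO
Why: Vanadium-catalysed epoxidation directed by the bishomoallylic 7α-hydroxyl, which is expected to lie under the α face of C1, should deliver oxygen to the α face of C1=C2; the resulting syn epoxy alcohol cannot close to an ether because backside attack is impossible.

Step 12
Reactants: 19 1α,2α-epoxy-4α-isopropyl-2β,7β-dimethyldecahydroazulene-5β,7α-diol; 20 4-acetoxybenzoyl chloride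
Product: 22 1α,2α-epoxy-7α-hydroxy-4α-isopropyl-2β,7β-dimethyldecahydroazulen-5β-yl 4-hydroxybenzoate (H-3a α; H-8a β), via acetate 21 (not isolated)
Conditions: 20, Et3N, DMAP (cat.), CH2Cl2, 0 to 20 °C; then pyrrolidine, 20 °C
Reagents that add atoms: 4-acetoxybenzoyl chloride (20), CC(=O)Oc1ccc(cc1)C(Cl)=O
Why: DMAP-catalysed acylation of the secondary 5β-alcohol (the tertiary 7-alcohol should not react) followed in the same flask by selective aminolysis of the much more reactive aryl acetate, which should free the phenol without touching the benzoate or the epoxide.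

**Compound list**

1 | thymol methyl ether (2-isopropyl-5-methylanisole) | COc1cc(C)ccc1C(C)C | starting material
2 | ethyl diazoacetate | CCOC(=O)C=[N+]=[N-] | starting material
3 | ethyl 3-methoxy-5-methyl-2-(propan-2-yl)bicyclo[4.1.0]hepta-2,4-diene-7-carboxylate (norcaradiene; ester exo) | CCOC(=O)[C@@H]1[C@H]2C(C(C)C)=C(OC)C=C(C)[C@@H]12 | intermediate (not isolated)
4 | ethyl (1S)-4-methoxy-6-methyl-3-(propan-2-yl)cyclohepta-2,4,6-triene-1-carboxylate | CCOC(=O)[C@H]1C=C(C)C=C(OC)C(C(C)C)=C1 | intermediate (key-step product)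
5 | methyltriphenylphosphonium bromide | C[P+](c1ccccc1)(c1ccccc1)c1ccccc1.[Br-] | starting material
6 | (1S)-4-methoxy-6-methyl-3-(propan-2-yl)cyclohepta-2,4,6-triene-1-carbaldehyde | O=C[C@H]1C=C(C)C=C(OC)C(C(C)C)=C1 | intermediate (not isolated)
7 | (7S)-7-ethenyl-3-methoxy-5-methyl-2-(propan-2-yl)cyclohepta-1,3,5-triene | C=C[C@H]1C=C(C)C=C(OC)C(C(C)C)=C1 | intermediate
8 | (4R)-4-ethenyl-6-methyl-2-(propan-2-yl)cyclohepta-2,6-dien-1-one | C=C[C@H]1CC(C)=CC(=O)C(C(C)C)=C1 | intermediate
9 | 2-methylallylmagnesium chloride | CC(=C)C[Mg]Cl | starting material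
10 | {[4-ethenyl-6-methyl-3-(2-methylprop-2-en-1-yl)-2-(propan-2-yl)cyclohepta-1,6-dien-1-yl]oxy}trimethylsilane (3,4-trans) | CC(C)C1=C(O[Si](C)(C)C)C=C(C)C[C@H](C=C)[C@H]1CC(C)=C | intermediate (not isolated)
11 | 4-epimer of 12 (4β-isopropyl, cis to the methallyl group) | CC(C)[C@@H]1[C@H](CC(C)=C)[C@@H](C=C)CC(C)=CC1=O | intermediate (not isolated)
12 | 5-ethenyl-3-methyl-6-(2-methylprop-2-en-1-yl)-7-(propan-2-yl)cyclohept-2-en-1-one (8aα-vinyl; 3aβ-methallyl; 4α-isopropyl) | CC(C)[C@H]1[C@H](CC(C)=C)[C@@H](C=C)CC(C)=CC1=O | intermediate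
13 | 4α-isopropyl-2,7-dimethyl-3,3a,4,5,8,8a-hexahydroazulen-5-one (H-3a α; H-8a β) | CC(C)[C@H]1[C@@H]2CC(C)=C[C@H]2CC(C)=CC1=O | intermediate
14 | 4α-isopropyl-2,7-dimethyl-3,3a,4,5,8,8a-hexahydroazulen-5α-ol | CC(C)[C@H]1[C@@H]2CC(C)=C[C@H]2CC(C)=C[C@H]1O | intermediate
15 | 6α,7α-epoxy-4α-isopropyl-2,7β-dimethyl-3,3a,4,5,6,7,8,8a-octahydroazulen-5α-ol | CC(C)[C@H]1[C@@H]2CC(C)=C[C@H]2C[C@@]3(C)O[C@H]3[C@H]1O | intermediate
16 | 6α,7α-epoxy-4α-isopropyl-2,7β-dimethyl-3,3a,4,6,7,8,8a-heptahydroazulen-5-one | CC(C)[C@H]1[C@@H]2CC(C)=C[C@H]2C[C@@]3(C)O[C@H]3C1=O | intermediate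
17 | 7α-hydroxy-4α-isopropyl-2,7β-dimethyl-3,3a,4,6,7,8,8a-heptahydroazulen-5-one | CC(C)[C@H]1[C@@H]2CC(C)=C[C@H]2C[C@@](C)(O)CC1=O | intermediate
18 | 4α-isopropyl-2,7β-dimethyl-3,3a,4,5,6,7,8,8a-octahydroazulene-5β,7α-diol | CC(C)[C@H]1[C@@H]2CC(C)=C[C@H]2C[C@@](C)(O)C[C@@H]1O | intermediate
19 | 1α,2α-epoxy-4α-isopropyl-2β,7β-dimethyldecahydroazulene-5β,7α-diol | CC(C)[C@H]1[C@@H]2C[C@@]3(C)O[C@H]3[C@H]2C[C@@](C)(O)C[C@@H]1O | intermediate
20 | 4-acetoxybenzoyl chloride | CC(=O)Oc1ccc(cc1)C(Cl)=O | starting material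
21 | 1α,2α-epoxy-7α-hydroxy-4α-isopropyl-2β,7β-dimethyldecahydroazulen-5β-yl 4-acetoxybenzoate | CC(C)[C@H]1[C@@H]2C[C@@]3(C)O[C@H]3[C@H]2C[C@@](C)(O)C[C@@H]1OC(=O)c1ccc(OC(C)=O)cc1 | intermediate (not isolated)
22 | 1α,2α-epoxy-7α-hydroxy-4α-isopropyl-2β,7β-dimethyldecahydroazulen-5β-yl 4-hydroxybenzoate (CNP0245441.1) | CC(C)[C@H]1[C@@H]2C[C@@]3(C)O[C@H]3[C@H]2C[C@@](C)(O)C[C@@H]1OC(=O)c1ccc(O)cc1 | target

**Step count**

Total: 12 steps. Longest linear sequence: 12 steps (1 and 2 to 22).

**Steps most likely to fail**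

1. Step 1 (Proposed new method). The chiral carboxylate may discriminate poorly between the two enantiotopic modes of carbene transfer (arene face combined with ester orientation), and carbene dimerisation or C–H insertion may compete. Fallback, setting out from 1 and 2: the established racemic Buchner reaction with Rh2(O2CCF3)4 under the same slow-addition conditions should give racemic ethyl 4-methoxy-6-methyl-3-(propan-2-yl)cyclohepta-2,4,6-triene-1-carboxylate F1. Preparative chromatography on a chiral stationary phase (supercritical CO2 with an alcohol modifier, near room temperature) then separates F1 into 4 and the unwanted ethyl (1R)-4-methoxy-6-methyl-3-(propan-2-yl)cyclohepta-2,4,6-triene-1-carboxylate F2. The route is rejoined at 4.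

2. Step 4. The organocopper reagent may also attack the C7 terminus of the cross-conjugated dienone, add to the carbonyl, or deprotonate at C8a, and the small vinyl group may give only modest face discrimination at C3a. Fallback, setting out from 7: hydrolysis under kinetic control (oxalic acid, aqueous THF, 0 °C) should give the β,γ-unsaturated ketone (4S)-4-ethenyl-6-methyl-2-(propan-2-yl)cyclohepta-2,5-dien-1-one F3, in which C3a is the only acceptor carbon. Hosomi–Sakurai allylation (2-methylallyltrimethylsilane, TiCl4, CH2Cl2, −78 °C) anti to the vinyl group should give 5-ethenyl-3-methyl-6-(2-methylprop-2-en-1-yl)-7-(propan-2-yl)cyclohept-3-en-1-one F4 as a mixture at the isopropyl-bearing carbon. DBU in CH2Cl2 then moves the ring double bond into conjugation and equilibrates that centre, which rejoins the route at 12.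

3. Step 11. Oxygen transfer from the hindered tertiary vanadate ester to the bishomoallylic alkene may be slow or may lose face selectivity. Fallback, setting out from 18, builds the epoxide by inversion instead of delivery:
   - Acylation with 20 (Et3N, DMAP) should give 7α-hydroxy-4α-isopropyl-2,7β-dimethyl-3,3a,4,5,6,7,8,8a-octahydroazulen-5β-yl 4-acetoxybenzoate F5.
   - Et3SiOTf and 2,6-lutidine should give its 7-O-triethylsilyl ether F6, whose silyloxy group blocks the α face.
   - N-Bromosuccinimide in aqueous DME should form the bromonium ion on the β face, and water should open it at the tertiary C2 to give the 1β-bromo-2α-hydroxy bromohydrin F7.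
   - K2CO3 in methanol should close the 1α,2α-epoxide with inversion at C1 and cleave the aryl acetate to give the 7-O-triethylsilyl ether of the target F8.
   - Bu4NF buffered with acetic acid removes the silyl group, which rejoins the route at 22.

**Further compounds**

F1 | step 1 | racemic ethyl 4-methoxy-6-methyl-3-(propan-2-yl)cyclohepta-2,4,6-triene-1-carboxylate | CCOC(=O)C1C=C(C)C=C(OC)C(C(C)C)=C1
F2 | step 1 | ethyl (1R)-4-methoxy-6-methyl-3-(propan-2-yl)cyclohepta-2,4,6-triene-1-carboxylate | CCOC(=O)[C@@H]1C=C(C)C=C(OC)C(C(C)C)=C1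
F3 | step 4 | (4S)-4-ethenyl-6-methyl-2-(propan-2-yl)cyclohepta-2,5-dien-1-one | C=C[C@H]1C=C(C)CC(=O)C(C(C)C)=C1
F4 | step 4 | 5-ethenyl-3-methyl-6-(2-methylprop-2-en-1-yl)-7-(propan-2-yl)cyclohept-3-en-1-one (5,6-trans; C7 mixture) | CC(C)C1[C@H](CC(C)=C)[C@@H](C=C)C=C(C)CC1=O
F5 | step 11 | 7α-hydroxy-4α-isopropyl-2,7β-dimethyl-3,3a,4,5,6,7,8,8a-octahydroazulen-5β-yl 4-acetoxybenzoate | CC(C)[C@H]1[C@@H]2CC(C)=C[C@H]2C[C@@](C)(O)C[C@@H]1OC(=O)c1ccc(OC(C)=O)cc1
F6 | step 11 | 4α-isopropyl-2,7β-dimethyl-7α-(triethylsilyloxy)-3,3a,4,5,6,7,8,8a-octahydroazulen-5β-yl 4-acetoxybenzoate | CC(C)[C@H]1[C@@H]2CC(C)=C[C@H]2C[C@@](C)(O[Si](CC)(CC)CC)C[C@@H]1OC(=O)c1ccc(OC(C)=O)cc1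
F7 | step 11 | 1β-bromo-2α-hydroxy-4α-isopropyl-2β,7β-dimethyl-7α-(triethylsilyloxy)decahydroazulen-5β-yl 4-acetoxybenzoate | CC(C)[C@H]1[C@@H]2C[C@@](C)(O)[C@H](Br)[C@H]2C[C@@](C)(O[Si](CC)(CC)CC)C[C@@H]1OC(=O)c1ccc(OC(C)=O)cc1
F8 | step 11 | 1α,2α-epoxy-4α-isopropyl-2β,7β-dimethyl-7α-(triethylsilyloxy)decahydroazulen-5β-yl 4-hydroxybenzoate | CC(C)[C@H]1[C@@H]2C[C@@]3(C)O[C@H]3[C@H]2C[C@@](C)(O[Si](CC)(CC)CC)C[C@@H]1OC(=O)c1ccc(O)cc1
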